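The lactone ring is cut at C4a–C4 and at O2–C3, which makes the isochromanone a formal [4+2] adduct of a benzoic acid and a 1,3-diene. The key step exploits that C4a is the only C–H carbon ortho to the carboxyl group of 4-methoxysalicylic acid, whose OH and OMe already sit at the future C8 and C6: carboxylate-directed C–H palladation, insertion of (E)-piperylene and enantioselective allylic C–O closure build the lactone ring and the C3 stereocentre in one oxidative operation from two commercial compounds. Cross-metathesis with undec-10-en-1-ol then installs the chain and hydrogenation saturates it; no protecting group is needed.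

Key step: step 1

Remark (assumption): (E)-penta-1,3-diene is used as the pure E isomer. Which antipode of the amino acid ligand in step 1 leads to the 3S lactone cannot be predicted with confidence; it is chosen by trial.

Step 1
Reactants: 1 2-hydroxy-4-methoxybenzoic acid; 2 (E)-penta-1,3-diene
Product: 3 (3S)-8-hydroxy-6-methoxy-3-[(E)-prop-1-en-1-yl]-3,4-dihydro-1H-isochromen-1-one
Conditions: Pd(OAc)2 (10 mol %), N-acetyl-tert-leucine (20 mol %, the antipode that gives the 3S lactone), KHCO3 (0.5 equiv), 2,5-di-tert-butyl-1,4-benzoquinone (1.2 equiv), 2 (3 equiv), t-AmylOH, 70 °C, sealed tube, Ar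
Reagents that add atoms: none
Why: Proposed new method: the potassium carboxylate of 1 binds the amino-acid-ligated divalent palladium and directs concerted metalation–deprotonation to C6–H, the only C–H ortho to the carboxyl, to give a five-membered aryl palladacycle; the unsubstituted vinyl end of 2 then inserts syn into the Ar–Pd bond (aryl to the CH2 terminus) to give an η3-allylpalladium carboxylate, the carboxylate oxygen closes onto the proximal allyl carbon, and the quinone reoxidises the zerovalent palladium that is released. The closest known reaction types are the annulation of ortho-thallated benzoic acids with 1,3-dienes under PdCl2 to 3-vinyl-3,4-dihydroisocoumarins, the enantioselective oxidative annulation of N-aryl ureas and N-alkoxybenzamides with 1,3-dienes under divalent palladium with chiral ligands, and the carboxylate-directed ortho-palladation of salicylic acids with the OH left free; new is the merger of carboxylate-directed C–H activation, diene insertion and asymmetric C–O closure in one catalytic cycle. The lactone ring closes by allylic C–O bond formation in a 6-exo sense at the allyl carbon next to the benzylic CH2 (the remaining C=C ends up outside the ring), since attack at the distal allyl carbon would demand an eight-membered ring. The C3 stereocentre should be controlled by the chiral N-acyl amino acid ligand, which stays chelated to palladium through the C–H cleavage and selects the face of the diene in the migratory insertion, after which the allyl face is fixed and C–O formation is stereospecific. The step needs C6–H over C3–H and C5–H (secured by carboxylate chelation, the electron-rich positions being out of reach of the directing group), insertion at the terminal rather than the methyl-bearing alkene (sterics), and annulation ahead of quinone-promoted diacyloxylation of the diene, Diels–Alder addition to the oxidant and protodecarboxylation of 1 (hindered quinone, no added acetate or chloride, no silver salt, 70 °C).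

Step 2
Reactants: 3 (3S)-8-hydroxy-6-methoxy-3-[(E)-prop-1-en-1-yl]-3,4-dihydro-1H-isochromen-1-one; 4 undec-10-en-1-ol
Product: 5 (3S)-8-hydroxy-3-[(E)-11-hydroxyundec-1-en-1-yl]-6-methoxy-3,4-dihydro-1H-isochromen-1-one
Conditions: 4 (3 equiv), second-generation Grubbs catalyst RuCl2(PCy3)(H2IMes)(=CHPh) (5 mol %), 1,4-benzoquinone (10 mol %), CH2Cl2, 40 °C
Reagents that add atoms: none
Why: Olefin cross-metathesis, in which the allylically oxygenated propenyl group of 3 homodimerises slowly, so an excess of the fast-reacting terminal alkene 4 should drive selective cross-coupling with loss of volatile propene; C3 is not touched and the E/Z ratio is irrelevant because the alkene is reduced next.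

Step 3
Reactants: 5 (3S)-8-hydroxy-3-[(E)-11-hydroxyundec-1-en-1-yl]-6-methoxy-3,4-dihydro-1H-isochromen-1-one
Product: 6 (3R)-8-hydroxy-3-(11-hydroxyundecyl)-6-methoxy-3,4-dihydro-1H-isochromen-1-one
Conditions: H2 (1 atm), RhCl(PPh3)3 (5 mol %), toluene/EtOH 1:1, rt
Reagents that add atoms: none
Why: Homogeneous catalytic hydrogenation with RhCl(PPh3)3 should reduce the disubstituted alkene without hydrogenolysis of the allylic C–O bond or reduction of lactone and arene; C3 is untouched, its descriptor changing from S to R only because the CIP ranking of the side chain falls below that of C4.

Compound list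
1 | 2-hydroxy-4-methoxybenzoic acid (4-methoxysalicylic acid) | COc1ccc(C(=O)O)c(O)c1 | starting material
2 | (E)-penta-1,3-diene (trans-piperylene) | C=C/C=C/C | starting material
3 | (3S)-8-hydroxy-6-methoxy-3-[(E)-prop-1-en-1-yl]-3,4-dihydro-1H-isochromen-1-one | COc1cc(O)c2c(c1)C[C@@H](/C=C/C)OC2=O | intermediate
4 | undec-10-en-1-ol | C=CCCCCCCCCCO | starting material
5 | (3S)-8-hydroxy-3-[(E)-11-hydroxyundec-1-en-1-yl]-6-methoxy-3,4-dihydro-1H-isochromen-1-one | COc1cc(O)c2c(c1)C[C@@H](/C=C/CCCCCCCCCO)OC2=O | intermediate
6 | (3R)-8-hydroxy-3-(11-hydroxyundecyl)-6-methoxy-3,4-dihydro-1H-isochromen-1-one | COc1cc(O)c2c(c1)C[C@@H](CCCCCCCCCCCO)OC2=O | target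

Total step count: 3
Longest linear sequence: 3 steps (1 → 3 → 5 → 6)

Steps most likely to fail

Step 1 (Proposed new method). The carboxylate-directed C–H palladation may be outrun by protodecarboxylation of the electron-rich acid or by quinone-promoted oxidation of the diene, and the diene insertion may proceed with poor facial selectivity. Fallback: the C–H bond is replaced by a C–Br bond and the known zerovalent-palladium heteroannulation of 1,3-dienes by ortho-halobenzoic acids is used, so that no oxidant is present. It sets out from diene 2 and comes back at 3. 1-Bromo-3,5-dimethoxybenzene F1 (purchased) would be formylated ortho to bromine (POCl3, DMF, 100 °C; Vilsmeier–Haack) to 2-bromo-4,6-dimethoxybenzaldehyde F2. BCl3 (CH2Cl2, −78 to 0 °C) should remove only the methyl group ortho to the formyl group, by chelation, to give 2-bromo-6-hydroxy-4-methoxybenzaldehyde F3. Pinnick oxidation (NaClO2, NaH2PO4, 2-methyl-2-butene, t-BuOH/H2O) would give 2-bromo-6-hydroxy-4-methoxybenzoic acid F4. F4 and 2 with Pd2(dba)3, K2CO3 and a chiral phosphoramidite or sulfinamide–phosphine ligand of the kind established for the asymmetric heteroannulation of dienes by 2-halophenols and 2-haloanilines (toluene, 80 °C) should give 3 by oxidative addition, diene insertion and carboxylate attack on the η3-allyl.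

Step 2. Self-metathesis of 4 and slow initiation at the allylically oxygenated propenyl group may leave 3 unconverted, and ruthenium hydride formed by catalyst decay may shift the double bond towards C3. Fallback: the chain is brought in with the diene instead of by metathesis. It sets out from 1 and comes back at 5. Undec-10-yn-1-ol F5 (purchased) would be hydroborated (HBpin 2.2 equiv, Cp2Zr(H)Cl 10 mol %, Et3N, 60 °C, aqueous work-up) to (E)-11-(4,4,5,5-tetramethyl-1,3,2-dioxaborolan-2-yl)undec-10-en-1-ol F6. Suzuki coupling with vinyl bromide (Pd(PPh3)4, aqueous K3PO4, THF, 50 °C, sealed) would give (E)-trideca-10,12-dien-1-ol F7. F7 then takes the place of 2 in step 1 (or in its fallback with F4) and should give 5 directly. Without amine ligands or O2, the quinone-driven palladium cycle is expected to oxidise the primary alcohol only slowly.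

Step 3. Ionisation or hydrogenolysis of the allylic C–O bond, or migration of the double bond to C3 before reduction, would erode the configuration. Fallback: metal-free reduction with diimide generated from 2-nitrobenzenesulfonohydrazide and Et3N (CH2Cl2, rt, repeated charges), a concerted syn transfer of two hydrogens that can neither ionise the allylic C–O bond nor move the double bond. It sets out from 5, comes back at 6 and makes no new compound (F0).

Further compounds
F1 | step 1 | 1-bromo-3,5-dimethoxybenzene (purchased) | COc1cc(Br)cc(OC)c1
F2 | step 1 | 2-bromo-4,6-dimethoxybenzaldehyde | COc1cc(Br)c(C=O)c(OC)c1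
F3 | step 1 | 2-bromo-6-hydroxy-4-methoxybenzaldehyde | COc1cc(O)c(C=O)c(Br)c1
F4 | step 1 | 2-bromo-6-hydroxy-4-methoxybenzoic acid | COc1cc(O)c(C(=O)O)c(Br)c1
F5 | step 2 | undec-10-yn-1-ol (purchased) | C#CCCCCCCCCCO
F6 | step 2 | (E)-11-(4,4,5,5-tetramethyl-1,3,2-dioxaborolan-2-yl)undec-10-en-1-ol | OCCCCCCCCC/C=C/B1OC(C)(C)C(C)(C)O1
F7 | step 2 | (E)-trideca-10,12-dien-1-ol | C=C/C=C/CCCCCCCCCO
F0 | step 3 | none | none
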